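The data were computed with made-up constants; the scatter is artificial.

| setting | theta | beta | blue | red |
|---|---|---|---|---|
| left-handed substrate | 0.50 M | 0.50 M | 0.50 M | 0.50 M |
| right-handed substrate | 0.50 M | 0.50 M | 0.50 M | 0.50 M |
| solid reagent | 0.75 M | 1.1 M | 1.50 M | 1.50 M |
| free catalyst | 1 mM | 1 mM | 1.0 mM | 1.0 mM |
| racemization catalyst | 1.3 mM | 1.3 mM | 1.3 mM | 1.3 mM |
| remark | run made earlier | run made earlier |  |  |
| time |  |  | 2.0 min | 0.60 min |

| run | time / s | right-handed substrate / % | left-handed substrate / % | left-handed product / % |
|---|---|---|---|---|
| theta | 10.0 | 49.8 | 49.9 | 0.2 |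
| theta | 12.0 | 49.9 | 49.0 | 0.5 |
| theta | 20.0 | 49.9 | 49.8 | 0.4 |
| theta | 40.0 | 49.1 | 48.4 | 1.5 |
| theta | 60.0 | 49.0 | 48.5 | 2.1 |
| theta | 90.0 | 47.6 | 47.4 | 3.5 |
| beta | 10.0 | 49.7 | 49.5 | 0.2 |
| beta | 12.0 | 50.0 | 50.0 | 0 |
| beta | 20.0 | 50.2 | 49.6 | 0.2 |
| beta | 40.0 | 49.4 | 49.4 | 1.2 |
| beta | 60.0 | 48.8 | 48.3 | 2.1 |
| beta | 90.0 | 47.4 | 47.3 | 3.5 |

(each reading ± 0.3 percentage points)

- free catalyst is single-handed; left-handed substrate and right-handed substrate are mirror images of each other, charged as a racemate, each of them at the stated concentration
- solid, in amounts per volume of the solution: solid reagent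
- at the start none of the solid reagent is in solution
- an excess is the difference of the two amounts in percent of their sum
- an excess is below zero if the other one leads

* which of the two ends with the higher excess of right-handed substrate over left-handed substrate among what is left of the two ("neither" if they lie within 2 percentage points) (blue / red / neither)
* excess of right-handed substrate over left-handed substrate among what is left of the two at the end, blue
* excess of right-handed substrate over left-handed substrate among what is left of the two at the end, red

**Zero first.** Take the racemate as the zero of the scale: the two substrates are charged equally, so the excess starts at nil and I need to know how far it leaves zero.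

**Product rate.** From 40.0 s to 90.0 s left-handed product gains 2 percentage points in theta and 2.3 points in beta, which holds more solid reagent. So I take one rate for both and for blue and red: 0.0258 min⁻¹, as a fraction of the charge.

**First gap.** At the last readings, right-handed substrate leads left-handed substrate by 0.15 points on average over theta and beta, so my first figure for the excess is about that.

**Weak link.** One such difference scatters by 0.42 points, more than the gap itself. So I average the gaps of both runs from 40.0 s on, which gives 0.33 points, with a standard error of 0.17 points. Two errors higher, the ceiling gap is 0.68 points. Ceiling gap over product rate gives 15.8 s: this is the hold-back time, the span of product-making that the gap can stand for.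

**My commitment.** Hold-back time times product rate, over the 95.0% of substrate left at the last theta reading, puts the ceiling for blue and red at 0.715%. That is below the margin of 2 points, so I say neither.

**The forecast.** It says neither, with 0.4% for blue (0% to 1.2%) and 0.25% for red (0% to 0.7%): “The excess should therefore settle at a small quasi-steady value of about 0.3%.”

**The flasks.** Blue ends at 0.0531% and red at 0.0468%, so the answer is neither.

    partner + free catalyst + left-handed substrate → free catalyst + left-handed product (k = 99.0 L² mol⁻² s⁻¹)
    partner + free catalyst + right-handed substrate → free catalyst + right-handed product (k = 46.0 L² mol⁻² s⁻¹)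
    left-handed substrate + racemization catalyst ⇌ right-handed substrate + racemization catalyst, rate k3*[racemization catalyst]*[left-handed substrate] forward; the back reaction follows from the equilibrium constant (k = 480 L mol⁻¹ s⁻¹)
    2 partner → self-condensation product (k = 0.0460 L mol⁻¹ s⁻¹)
    2 racemization catalyst ⇌ resting dimer (K = 1500 L mol⁻¹, k = 470 L mol⁻¹ s⁻¹)
    solid reagent ⇌ partner, rate k6*(cs6 - [partner]) while solid is left; crystals form when [partner] > cs6 (solubility = 0.210 M, k = 0.00340 s⁻¹)

**Why so low.** The loss of left-handed substrate to right-handed substrate, running both ways, holds the excess down: blue without that step ends at 2.72%, against 0.0531%. Blue's left-handed product gains 2.7 points between 1.00 min and 2.00 min, so the hold-back time gives a ceiling of 0.772%, and blue stands under it.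

**A neighbour.** Red charged with 4.0 × 10⁻⁴ M of free catalyst makes 0.636% left-handed product by 0.600 min, so the hold-back time sets its ceiling at 0.282%; that flask gives 0.0313%.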